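The winter run carried 1.51 times the catalyst of the summer run, yet its substrate fell 1.03 times as fast, so I took gas uptake as the rate-limiting step.

in all of them: gas phase 79 mM (held)

| flask | substrate | protic impurity | catalyst | remark | time |
|---|---|---|---|---|---|
| summer | 1.8 M | 0.90 M | 65 mM | run made earlier |  |
| winter | 1.8 M | 0.90 M | 98 mM | run made earlier |  |
| midnight | 0.90 M | 0.90 M | 130 mM | run made earlier |  |
| flask | 1.8 M | 0.900 M | 130 mM |  | 4.0 h |

| run | time / h | target / % | substrate / % |
|---|---|---|---|
| summer | 0.500 | 9.3 | 90.4 |
| summer | 1.00 | 18.9 | 80.6 |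
| summer | 1.50 | 27.8 | 70.9 |
| summer | 2.00 | 35.8 | 61.4 |
| summer | 2.50 | 43.9 | 51.5 |
| summer | 3.00 | 51.7 | 42.8 |
| winter | 0.500 | 10.3 | 90.1 |
| winter | 1.00 | 19.2 | 80.4 |
| winter | 1.50 | 28.5 | 70.4 |
| winter | 2.00 | 37.3 | 60.1 |
| winter | 2.50 | 45.1 | 49.8 |
| winter | 3.00 | 52.8 | 41.3 |
| midnight | 0.250 | 9.6 | 90.8 |
| midnight | 0.500 | 18.6 | 81.1 |
| midnight | 0.833 | 31.4 | 68.5 |
| midnight | 1.50 | 53.7 | 43.6 |
| midnight | 3.00 | 85.4 | 3.4 |

(standard deviation of a reading: 0.3 percentage points)

- target at 4.0 h, in percent of the substrate charged
- concentration of dissolved gas in solution at 4.0 h, in percent of saturation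

- at the start none of the gas is dissolved
- the numbers in the tables scatter with a standard deviation of 0.3 percentage points
- what may be going on: gas phase <-> dissolved gas; substrate + dissolved gas + catalyst -> catalyst + target; dissolved gas + catalyst <-> idle complex; dissolved gas + protic impurity -> quenched reagent; target <-> isomer of the product

My bench rule was to count substrate off at a fixed molar rate, the uptake rate: the molar fall of c(substrate) per hour on the straight part of a run. The midnight run, with the catalyst of the flask, gave 0.340 M h⁻¹. That left 24.5 % of the substrate in the flask at 4.0 h.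

The rule has a border. Over its last interval the midnight run fell at 0.241 M h⁻¹, a ratio of 0.709 to the uptake rate, so it left the line below c(substrate) = 0.392 M. The flask would end at 0.441 M, 1.12 times that level, barely inside.

The balance gap of the summer run, grown with the square of time while target builds linearly, gave 9.78 % as isomer, so I committed to 65.7 % of target. The late midnight slope put the substrate level b, at which uptake slackens, at 0.0580 M, and b over c(substrate) plus b gave me 11.6 % of saturation.

The forecast stood higher on both, at 68 % and 15 %, holding that “gas transfer is limiting”.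

The flask gave 68.1 % of target and 8.52 % of saturation, with 21 % of its substrate left against my 24.5 %.

    gas phase ⇌ dissolved gas, rate k1*(csat - [dissolved gas]) (kL = 4.80 h⁻¹)
    substrate + dissolved gas + catalyst → catalyst + target (k = 1000 M⁻² h⁻¹)
    dissolved gas + catalyst ⇌ idle complex, settled at all times (K = 6.50 M⁻¹)
    dissolved gas + protic impurity → quenched reagent (k = 2.80 M⁻¹ h⁻¹)
    target ⇌ isomer of the product (K = 1.50, k = 0.0780 h⁻¹)

At 1.97 h the flask's target step used dissolved gas 56 times as fast as the quench by protic impurity. By that target step dissolved gas then had a half-life of 0.30 min, short against the 4.0 h of the run. Counted off at 0.340 M h⁻¹, a neighbour flask with 1.1 M of substrate reaches the border level of 0.392 M after 2.08 h, sooner than 4.0 h, so the count stops serving there, and at 4.00 h that flask held 0.42 % of its substrate.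

The earlier runs and the new flask were computed for substances that don't exist; noise was put on by code.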